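Count the starting material: it stands as starting material, target or cross product, and in the last cedar reading these shares add to 100 %, so two shares give the third.

| setting | larch | cedar | Wednesday's | Thursday's |
|---|---|---|---|---|
| starting material | 0.20 M | 0.20 M | 0.20 M | 0.20 M |
| partner | 0.095 M | 0.38 M | 0.450 M | 0.180 M |
| second substrate | 0.10 M | 0.10 M | 0.100 M | 0.100 M |
| protic impurity | 0.10 M | 0.10 M | 0.100 M | 0.100 M |
| remark | run made earlier | run made earlier |  |  |
| time |  |  | 3.0 h | 3.0 h |

- larch (time / min: cross product / %, starting material / %, target / %): 30.0: 31.0, 61.1, 9.9; 60.0: 34.2, 58.1, 8.6; 90.0: 32.7, 56.6, 9.6; 120: 35.3, 57.3, 9.8
- cedar (time / min: cross product / %, starting material / %, target / %): 15.0: 19.8, 48.0, 33.0; 40.0: 28.1, 38.0, 35.8; 80.0: 29.8, 35.4, 33.5; 120: 30.6, 34.6, 34.8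

(standard deviation of a reading: 1 percentage point)

- which of these there is most of at the end, counted by the starting material in it, Wednesday's (target / starting material / cross product)
- which of these there is most of at the end, counted by the starting material in it, Thursday's (target / starting material / cross product)
- how much there is at the end of the one of these that leads, in percent of the starting material charged: Wednesday's
- how much there is at the end of the one of these that leads, in percent of the starting material charged: Thursday's



Now fold the partner into one number. Take the target of the last two readings, where it stands flat within the scatter, and divide it by the partner equivalents, the partner charged per starting material charged. Larch gives 0.204: call this the capture, the share of the charged partner that ends in target, a selectivity for the partner. Cedar gives 0.180.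

Multiply capture by equivalents. For Wednesday's, with 2.25 equivalents and cedar's capture, I reckon target at 40.4 %. With cedar's cross product of 30.6 %, that leaves 29.0 % starting material, so target leads. For Thursday's, with 0.900 equivalents and the mean of both captures and both cross products, I reckon target at 17.3 % and cross product at 33.0 %. That leaves 49.8 % starting material, which leads.

Was one number enough? The captures differ by 0.0240, which moves Thursday's target by 2.2 percentage points, less than the lead of 17 points, so Thursday's leader stands. For Wednesday's one number is not enough: the same difference moves target by 5.5 points, and target lost there counts as starting material kept, so a drop of that size cuts Wednesday's lead over starting material from 11 points to 0.47 points, against a scatter of 1 point. Wednesday's target stands as my reckoning, not as a leader this test secures.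

The forecast, holding that “target scales almost linearly with partner charged”, names target at 40 % for Wednesday's and starting material at 49.5 % for Thursday's, the same leaders as mine.

Wednesday's ends with target leading at 39.3 %, and Thursday's with starting material leading at 48.7 %.

    starting material + partner → target (k = 0.330 M⁻¹ min⁻¹)
    second substrate + partner → second product (k = 0.0150 M⁻¹ min⁻¹)
    starting material + second substrate → cross product (k = 0.310 M⁻¹ min⁻¹)
    second substrate + protic impurity → quenched substrate (k = 0.240 M⁻¹ min⁻¹)
    partner → decomposed reagent (k = 0.220 min⁻¹)

Their captures come to 0.175 for Wednesday's and 0.198 for Thursday's, lower in Wednesday's, where more partner was charged. Now take a neighbour of Thursday's charged with 0.045 M of partner, which is 0.225 equiv. Larch's capture gives it 4.59 % target. That neighbour ends with 4.75 % target and 60.2 % starting material.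

(The runs were generated by integration for an exercise; the scatter is artificial.)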